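**Design of a synthesis of 2-(7-hydroxy-2,2-dimethylchroman-5-yl)-7-(2-methylbut-3-en-2-yl)-1-benzofuran-4,6-diol (20)**

Locants without a prime refer to the benzofuran (ring A is its benzo ring), primed locants to the chroman (ring C is its benzo ring).

## The problem

The target is a 2-arylbenzofuran in which C2 is bonded to C5' of a 2,2-dimethylchroman, so the aryl–furan bond sits next to the ring-fusion carbon C4a' and is ortho-hindered. Ring C carries oxygen only at C7' and C8a', which places the benzofuran at the less accessible position beside the C4' chain; electrophilic chroman annulation onto a simple 5-arylresorcinol would not reliably give this pattern. The molecule has no stereocentre, so there is nothing to control or to relay. Three phenols (O4, O6, O7') must be told apart, because only O6 may serve as the anchor that delivers the tertiary allyl group to C7. That 1,1-dimethylallyl group, ortho to a free phenol, cyclises under acid, is reduced under hydrogenolysis and rearranges further on prolonged heating, so it has to come late and the route has to end under mild base. Both benzo rings are very electron-rich, so they are prone to air oxidation in base and to attack by formaldehyde equivalents during acetal cleavage. The enabling feature is the oxygen pattern of ring C: C5'(benzofuranyl)–C6'–C7'(O)–C8'–C8a'(O)–C4a'(CH2) is the pattern of a folded 1,3,5-triketone whose terminal ketone carbon bears the benzofuran and therefore has no α-hydrogen on that side.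

## Retrosynthesis

**C7–CMe2 bond.** Target 20 is traced to triacetate 19, and 19 to the O6 prenyl ether 17 by an aromatic Claisen rearrangement. The alternatives are worse: direct Friedel–Crafts alkylation gives the linear prenyl isomer without site control, and carrying the group from the start would expose it to the acid and hydrogenolysis steps. Ether 17 lacks the sensitive group and comes from phenol 15 and alcohol 16. The forward reaction must migrate to C7 rather than C5, and the liberated phenol must be trapped at once (as 19) so that the intermediate 18 does not react further.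

**O6 differentiation.** Phenol 15 is traced to benzyl ether 14 and this to diol 13. Only O–C(benzyl) and O–acyl bonds are cut. The point is that O6 carries a benzyl group from the first step while O4 and O7' are acetylated; the acetates survive hydrogenolysis, etherification and heat and are removed at the end by methanolysis. The forward steps ask only that the benzofuran C2=C3 bond survives hydrogenolysis.

**O1'–C2' bond of the chroman.** Diol 13 is traced to resorcinol 11 by cutting the aryl ether bond at the tertiary carbon and restoring the MOM ether at O4 (through 12). The tertiary alcohol of 11 sits ortho to only one phenol, so the closure has one possible direction. The forward reaction must cleave the acetal in a medium that traps the formaldehyde equivalent before the rings are exposed to the cyclodehydration acid.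

**C4a'–C5' bond (ring C).** Resorcinol 11 is traced to triketone 10 by the polyketide-type aldol. This cut removes the aromatic ring together with its substitution problem: the hindered aryl–furan junction becomes an ordinary ketone, and the regiochemistry of ring C is written into the chain. Cutting the C2–C5' bond instead would demand a separately made, regiodefined chroman coupling partner. The forward reaction must favour C-cyclisation over O-cyclisation and over chain cleavage.

**C4–C5 bond of the chain (C8'–C8a').** Triketone 10 is traced to diketone 8 and lactone 9. The γ-carbon of 8 is its only second acidic site, so the dianion forms at one position only, and 9 delivers the last five carbons with the tertiary alcohol already in place.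

**C2–C3 bond of the chain (C6'–C7').** Diketone 8 comes from methyl ketone 6 and ester 7 by a crossed Claisen condensation, a two-carbon extension with no selectivity issue.

**Furan ring (O1–C2 and C2–C3).** Ketone 6 is traced to salicylaldehyde 3 and chloroketone 4. One condensation closes the furan and installs the acetyl group that later becomes C5'.

**Ring A protection.** Aldehyde 3 comes from 2 and 2 from 1. The para oxygen (later O6) receives the benzyl group first, one of the two equivalent ortho oxygens (later O4) the MOM group, and the remaining chelated hydroxyl becomes the furan oxygen.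

## Roads not taken

**Alternative 1:** Ring contraction of a flavanone. The cut is the C3–C3a bond: flavanone A1 would be treated with a hypervalent iodine oxidant in an acidic orthoformate medium, ring A would shift from C4 to C3, and the pyranone would contract to the dihydrobenzofuran ester A2.
- Merits: A1 comes from a simple chalcone-type condensation, and the chelated 5-hydroxyl of the flavanone series distinguishes the future O4 from O6 without any selective alkylation. In that respect it is better than the opening steps of the chosen plan.
- Weak points: the electron-rich chroman aryl group at C2 of A1 is itself a good migrating group, so isoflavone formation competes, and the tosylates meant to suppress this also lower the migratory aptitude of ring A. A2 still carries an ester at C3 and two stereocentres that must be destroyed by hydrolysis, decarboxylation and dehydrogenation. Ring C must be supplied as a regiodefined chroman aldehyde.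
- Comparison: the chosen plan sets against the easier phenol differentiation a ring C whose substitution is fixed by chain connectivity, no oxidation-level corrections after the key step, and no purchased chroman fragment.

**Alternative 2:** Furan closure last. The cut is the C2–C3 bond: the arylmethyl ether A3 of a fully substituted salicylaldehyde would be deprotonated at its benzylic carbon by a phosphazene superbase, add to the ortho aldehyde and dehydrate to the tris-MOM ether A4.
- Merits: it is the most convergent option, and after the key step only deprotection remains. It is clearly better in convergency and in the number of steps after the key step.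
- Weak points: both halves of A3 are hard to make. The aldehyde half needs the tertiary allyl group beside the etherified oxygen, and the chroman half needs a benzylic halide at C5'. The O-alkylation joins two hindered partners, the benzylic anion is poorly stabilised on so electron-rich a ring and can undergo Wittig rearrangement, and releasing 20 from A4 requires acid next to the acid-labile 1,1-dimethylallyl phenol.
- Comparison: the chosen plan is linear and longer after its key step, but its fragments are commodity chemicals and its last step is a mild methanolysis.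

**Alternative 3:** Ring A by Danheiser benzannulation. The cuts are C4–C5, C6–C7 and C3a–C4: photochemical Wolff rearrangement of furyl diazoketone A5 would give a furylketene, which adds silyloxyalkyne A6 and electrocyclises onto the furan to give phenol A7.
- Merits: three bonds and ring A form in one operation, and A7 emerges with O4 free and O6 silylated, so the phenols are differentiated by the bond construction itself. This is better than the selective benzylation the chosen plan relies on.
- Weak points: A5 presupposes a 5-(chroman-5-yl)furan-2-carboxylic acid, so ring C and its aryl–furan bond must be made by cross-coupling to a pre-formed, regiodefined chroman. The diazoketone photolysis and the ynol ether are less convenient than condensation chemistry, the electrocyclisation has to engage an aromatic furan double bond, and the endgame through the O6 prenyl ether is the same as in the chosen plan.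
- Comparison: the chosen plan needs more care in protecting ring A but builds ring C and the hindered biaryl-type junction from a lactone and an acetyl group without cross-coupling or photochemistry.

Key step: step 6

Assumption: triketone 10 is written in its open triketo form although it will exist as a mixture of enol and cyclic hemiketal tautomers, which is carried forward without separation.

## Route

Step 1
Reactants: 1 2,4,6-trihydroxybenzaldehyde
Product: 2 4-(benzyloxy)-2,6-dihydroxybenzaldehyde
Conditions: BnBr (1.0 equiv), NaHCO3 (1.2 equiv), MeCN, 70 °C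
Reagents that add atoms: benzyl bromide, BrCc1ccccc1
Why: Williamson etherification under a base too weak to ionise more than the most acidic phenol; the 4-OH is para to the formyl group and not held in the intramolecular hydrogen bond, so it should be alkylated in preference to the chelated ortho hydroxyls, and one equivalent of halide limits dibenzylation.

Step 2
Reactants: 2 4-(benzyloxy)-2,6-dihydroxybenzaldehyde
Product: 3 4-(benzyloxy)-2-hydroxy-6-(methoxymethoxy)benzaldehyde
Conditions: MOMCl (1.05 equiv), i-Pr2NEt (1.5 equiv), CH2Cl2, 0 °C → rt
Reagents that add atoms: chloromethyl methyl ether, COCCl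
Why: Acetal formation on one of two equivalent ortho phenols; once one is capped the other is locked in a six-membered hydrogen bond to the aldehyde and should resist a second alkylation, the same bias that leaves one hydroxyl free when the parent aldehyde is bis-protected.

Step 3
Reactants: 3 4-(benzyloxy)-2-hydroxy-6-(methoxymethoxy)benzaldehyde; 4 chloroacetone
Product: 6 1-[6-(benzyloxy)-4-(methoxymethoxy)-1-benzofuran-2-yl]ethan-1-one, via O-alkylated aldehyde 5 (not isolated)
Conditions: K2CO3 (2.5 equiv), DMF, 80 °C
Reagents that add atoms: none
Why: Rap–Stoermer condensation: O-alkylation of the phenoxide by the α-chloroketone, then intramolecular aldol of the activated methylene onto the ortho aldehyde and dehydration to the aromatic furan; the ethers are stable to carbonate.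

Step 4
Reactants: 6 1-[6-(benzyloxy)-4-(methoxymethoxy)-1-benzofuran-2-yl]ethan-1-one; 7 ethyl acetate
Product: 8 1-[6-(benzyloxy)-4-(methoxymethoxy)-1-benzofuran-2-yl]butane-1,3-dione
Conditions: NaH (2.5 equiv), EtOAc (5 equiv), THF, 0 → 65 °C; AcOH quench
Reagents that add atoms: none
Why: Crossed Claisen condensation of the methyl ketone enolate with ethyl acetate, driven to completion by formation of the stabilised diketonate; the ketone has a single enolisable position.

Step 5
Reactants: 8 1-[6-(benzyloxy)-4-(methoxymethoxy)-1-benzofuran-2-yl]butane-1,3-dione; 9 6,6-dimethyloxan-2-one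
Product: 10 1-[6-(benzyloxy)-4-(methoxymethoxy)-1-benzofuran-2-yl]-9-hydroxy-9-methyldecane-1,3,5-trione
Conditions: LiN(i-Pr)2 (3.1 equiv), THF, −78 → 0 °C; then 9 (1.2 equiv), −78 °C → rt; AcOH quench
Reagents that add atoms: none
Why: γ-Acylation of a β-diketone dianion: the terminal methyl carbanion, the only second acidic site of 8, adds to the lactone carbonyl and the tetrahedral intermediate opens to the tertiary alkoxide; the third equivalent of base absorbs the proton of the more acidic triketone so that the dianion is not quenched.

Step 6
Reactants: 10 1-[6-(benzyloxy)-4-(methoxymethoxy)-1-benzofuran-2-yl]-9-hydroxy-9-methyldecane-1,3,5-trione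
Product: 11 5-[6-(benzyloxy)-4-(methoxymethoxy)-1-benzofuran-2-yl]-4-(3-hydroxy-3-methylbutyl)benzene-1,3-diol
Conditions: KOH (2 M), H2O/MeOH 1:1, argon, 60 °C; then AcOH to pH 5
Reagents that add atoms: none
Why: Under aqueous hydroxide the hemiketal form opens and 10 is held as its enolates; reversible deprotonation at C6 of the chain (the future C4a') gives the terminal enolate of the C5 carbonyl, which adds to the benzofuran-2-yl ketone carbon C1 (the future C5'). The aldolate loses hydroxide by E1cB elimination and the cyclohexenedione tautomerises to the resorcinol, so aromatisation makes the closure irreversible and pulls the unfavourable pre-equilibria forward. The closest known reaction type is the base-mediated cyclisation of 1,3,5-triketones, or of the 2,6-disubstituted 4-pyranones that hydroxide opens to them, to 5-substituted resorcinols, including cases with an aryl ketone as the electrophilic terminus. Ring C closes in a 6-(enolendo)-exo-trig aldol mode, forming the C4a'–C5' bond. No stereocentre is created, since the carbinol carbon of the aldol adduct becomes aromatic. Regioselectivity is fixed by the substrate, because the aryl ketone has no α-hydrogen on its benzofuran side and every other enolate/carbonyl pairing would close a four-membered ring. C-cyclisation must also win over pyranone formation and retro-Claisen cleavage; the alkaline aqueous medium (pyranone closure is acid-promoted and reversed by hydroxide), the moderate temperature and the exclusion of oxygen are chosen for this. The MOM and benzyl ethers and the tertiary alcohol are inert to aqueous KOH.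

Step 7
Reactants: 11 5-[6-(benzyloxy)-4-(methoxymethoxy)-1-benzofuran-2-yl]-4-(3-hydroxy-3-methylbutyl)benzene-1,3-diol
Product: 13 6-(benzyloxy)-2-(7-hydroxy-2,2-dimethylchroman-5-yl)-1-benzofuran-4-ol, via MOM-free triol 12 (not isolated)
Conditions: 3 M HCl, MeOH, 50 °C; then evaporation and p-TsOH·H2O (10 mol%), PhMe, 80 °C
Reagents that add atoms: none
Why: Acetal methanolysis first, so that the formaldehyde equivalent is trapped by methanol and cannot alkylate the electron-rich rings; acid-catalysed cyclodehydration then captures the tertiary carbocation with the only ortho phenol (6-exo closure to the 2,2-dimethylchroman), and any methyl ether or alkene formed from the alcohol in the first stage funnels through the same cation.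

Step 8
Reactants: 13 6-(benzyloxy)-2-(7-hydroxy-2,2-dimethylchroman-5-yl)-1-benzofuran-4-ol
Product: 14 2-[7-(acetyloxy)-2,2-dimethylchroman-5-yl]-6-(benzyloxy)-1-benzofuran-4-yl acetate
Conditions: Ac2O (3 equiv), pyridine, DMAP (cat.), CH2Cl2, rt
Reagents that add atoms: acetic anhydride, CC(=O)OC(C)=O
Why: DMAP-catalysed O-acylation of both free phenols; the acetates mask O4 and O7' through hydrogenolysis, etherification and the thermal rearrangement and are removable by mild methanolysis.

Step 9
Reactants: 14 2-[7-(acetyloxy)-2,2-dimethylchroman-5-yl]-6-(benzyloxy)-1-benzofuran-4-yl acetate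
Product: 15 2-[7-(acetyloxy)-2,2-dimethylchroman-5-yl]-6-hydroxy-1-benzofuran-4-yl acetate
Conditions: H2 (1 atm), 10% Pd/C, EtOAc, rt
Reagents that add atoms: none
Why: Hydrogenolysis of the benzyl ether; the aromatic furan double bond of a 2-arylbenzofuran is not reduced under these conditions, and the aprotic solvent avoids transesterification of the aryl acetates.

Step 10
Reactants: 15 2-[7-(acetyloxy)-2,2-dimethylchroman-5-yl]-6-hydroxy-1-benzofuran-4-yl acetate; 16 3-methylbut-2-en-1-ol
Product: 17 2-[7-(acetyloxy)-2,2-dimethylchroman-5-yl]-6-[(3-methylbut-2-en-1-yl)oxy]-1-benzofuran-4-yl acetate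
Conditions: PPh3 (1.3 equiv), DIAD (1.3 equiv), THF, 0 °C → rt
Reagents that add atoms: none
Why: Mitsunobu etherification of the single free phenol with the primary allylic alcohol; the neutral conditions avoid the acetyl scrambling that carbonate-mediated alkylation could cause.

Step 11
Reactants: 17 2-[7-(acetyloxy)-2,2-dimethylchroman-5-yl]-6-[(3-methylbut-2-en-1-yl)oxy]-1-benzofuran-4-yl acetate
Product: 19 2-[7-(acetyloxy)-2,2-dimethylchroman-5-yl]-7-(2-methylbut-3-en-2-yl)-1-benzofuran-4,6-diyl diacetate, via C7-rearranged phenol 18 (not isolated)
Conditions: Ac2O (5 equiv), NaOAc (1 equiv), PhNEt2, 190 °C, sealed tube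
Reagents that add atoms: acetic anhydride, CC(=O)OC(C)=O
Why: Aromatic Claisen rearrangement with allylic inversion delivers the 1,1-dimethylallyl group ortho to O6; C7 is preferred because the C6–C7 bond has the higher double-bond character in a benzofuran and C5 is flanked by the C4 acetate, and the para position is the ring fusion. In situ acetylation of the new phenol blocks cyclisation onto the alkene and further sigmatropic shifts.

Step 12
Reactants: 19 2-[7-(acetyloxy)-2,2-dimethylchroman-5-yl]-7-(2-methylbut-3-en-2-yl)-1-benzofuran-4,6-diyl diacetate
Product: 20 2-(7-hydroxy-2,2-dimethylchroman-5-yl)-7-(2-methylbut-3-en-2-yl)-1-benzofuran-4,6-diol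
Conditions: K2CO3 (0.3 equiv), MeOH, argon, 0 °C → rt; then aq. NH4Cl
Reagents that add atoms: none
Why: Base-catalysed transesterification of the three aryl acetates; the non-acidic conditions and buffered quench leave the 1,1-dimethylallyl group beside the free phenol intact, and the inert atmosphere protects the electron-rich triphenol.

## Compound list

1 | 2,4,6-trihydroxybenzaldehyde | O=Cc1c(O)cc(O)cc1O | starting material
2 | 4-(benzyloxy)-2,6-dihydroxybenzaldehyde | O=Cc1c(O)cc(OCc2ccccc2)cc1O | intermediate
3 | 4-(benzyloxy)-2-hydroxy-6-(methoxymethoxy)benzaldehyde | O=Cc1c(O)cc(OCc2ccccc2)cc1OCOC | intermediate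
4 | chloroacetone (1-chloropropan-2-one) | CC(=O)CCl | starting material
5 | 4-(benzyloxy)-2-(methoxymethoxy)-6-(2-oxopropoxy)benzaldehyde | CC(=O)COc1cc(OCc2ccccc2)cc(OCOC)c1C=O | intermediate
6 | 1-[6-(benzyloxy)-4-(methoxymethoxy)-1-benzofuran-2-yl]ethan-1-one | CC(=O)c1cc2c(OCOC)cc(OCc3ccccc3)cc2o1 | intermediate
7 | ethyl acetate | CCOC(C)=O | starting material
8 | 1-[6-(benzyloxy)-4-(methoxymethoxy)-1-benzofuran-2-yl]butane-1,3-dione | CC(=O)CC(=O)c1cc2c(OCOC)cc(OCc3ccccc3)cc2o1 | intermediate
9 | 6,6-dimethyloxan-2-one | CC1(C)CCCC(=O)O1 | starting material
10 | 1-[6-(benzyloxy)-4-(methoxymethoxy)-1-benzofuran-2-yl]-9-hydroxy-9-methyldecane-1,3,5-trione | CC(C)(O)CCCC(=O)CC(=O)CC(=O)c1cc2c(OCOC)cc(OCc3ccccc3)cc2o1 | intermediate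
11 | 5-[6-(benzyloxy)-4-(methoxymethoxy)-1-benzofuran-2-yl]-4-(3-hydroxy-3-methylbutyl)benzene-1,3-diol | CC(C)(O)CCc1c(O)cc(O)cc1-c1cc2c(OCOC)cc(OCc3ccccc3)cc2o1 | intermediate
12 | 5-[6-(benzyloxy)-4-hydroxy-1-benzofuran-2-yl]-4-(3-hydroxy-3-methylbutyl)benzene-1,3-diol | CC(C)(O)CCc1c(O)cc(O)cc1-c1cc2c(O)cc(OCc3ccccc3)cc2o1 | intermediate
13 | 6-(benzyloxy)-2-(7-hydroxy-2,2-dimethylchroman-5-yl)-1-benzofuran-4-ol | CC1(C)CCc2c(O1)cc(O)cc2-c1cc2c(O)cc(OCc3ccccc3)cc2o1 | intermediate
14 | 2-[7-(acetyloxy)-2,2-dimethylchroman-5-yl]-6-(benzyloxy)-1-benzofuran-4-yl acetate | CC(=O)Oc1cc(-c2cc3c(OC(C)=O)cc(OCc4ccccc4)cc3o2)c2c(c1)OC(C)(C)CC2 | intermediate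
15 | 2-[7-(acetyloxy)-2,2-dimethylchroman-5-yl]-6-hydroxy-1-benzofuran-4-yl acetate | CC(=O)Oc1cc(-c2cc3c(OC(C)=O)cc(O)cc3o2)c2c(c1)OC(C)(C)CC2 | intermediate
16 | 3-methylbut-2-en-1-ol | CC(C)=CCO | starting material
17 | 2-[7-(acetyloxy)-2,2-dimethylchroman-5-yl]-6-[(3-methylbut-2-en-1-yl)oxy]-1-benzofuran-4-yl acetate | CC(=O)Oc1cc(-c2cc3c(OC(C)=O)cc(OCC=C(C)C)cc3o2)c2c(c1)OC(C)(C)CC2 | intermediate
18 | 2-[7-(acetyloxy)-2,2-dimethylchroman-5-yl]-6-hydroxy-7-(2-methylbut-3-en-2-yl)-1-benzofuran-4-yl acetate | CC(=O)Oc1cc(-c2cc3c(OC(C)=O)cc(O)c(C(C)(C)C=C)c3o2)c2c(c1)OC(C)(C)CC2 | intermediate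
19 | 2-[7-(acetyloxy)-2,2-dimethylchroman-5-yl]-7-(2-methylbut-3-en-2-yl)-1-benzofuran-4,6-diyl diacetate | CC(=O)Oc1cc(-c2cc3c(OC(C)=O)cc(OC(C)=O)c(C(C)(C)C=C)c3o2)c2c(c1)OC(C)(C)CC2 | intermediate
20 | 2-(7-hydroxy-2,2-dimethylchroman-5-yl)-7-(2-methylbut-3-en-2-yl)-1-benzofuran-4,6-diol | C=CC(C)(C)c1c(O)cc(O)c2cc(-c3cc(O)cc4c3CCC(C)(C)O4)oc12 | target

## Step count and risk

Total: 12 steps. Longest linear sequence: 12 steps (1 → 20).

**Step 6 (key step).** The most likely failure is retro-Claisen cleavage of the chain by hydroxide outrunning the cyclisation. The nucleophilic C6 enolate is the least acidic position of the triketone, and the aryl ketone is deactivated both as part of a diketonate and by the electron-rich benzofuran. O-cyclised forms (hemiketal, pyranone-type) may also persist.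
Fallback: abandon the ring construction and buy ring C ready-made for a cross-coupling, setting out from 3 and returning at 13.
- Ramirez olefination of 3 (CBr4, PPh3) would give 5-(benzyloxy)-2-(2,2-dibromoethenyl)-3-(methoxymethoxy)phenol F1, and intramolecular C–O coupling (CuI, K3PO4, THF) the 6-(benzyloxy)-2-bromo-4-(methoxymethoxy)-1-benzofuran F2.
- Phloroglucinol and 2-methylbut-3-en-2-ol (BF3·OEt2) would give 2,2-dimethylchroman-5,7-diol F3.
- Silylation of the less hindered 7-hydroxyl would give 7-[(tert-butyldimethylsilyl)oxy]-2,2-dimethylchroman-5-ol F4, triflation its trifluoromethanesulfonate F5, and Miyaura borylation (B2pin2, PdCl2(dppf), KOAc) the pinacol boronate F6.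
- Suzuki–Miyaura coupling of F2 with F6 (Pd(PPh3)4, K3PO4) would give the silyl-protected 2-arylbenzofuran F7, from which HCl in MeOH removes the silyl and MOM groups to give 13.

**Step 5.** The most likely failure is proton transfer from the α-methylene of lactone 9 to the strongly basic dianion, together with slow addition to a carbonyl whose ring oxygen bears a gem-dimethyl carbon; both would return 8.
Fallback: reverse the polarity so that the acyl donor cannot enolise, setting out from 3 and 9 and returning at 10.
- Aldehyde 3 and ethyl bromoacetate (K2CO3, DMF) would give ethyl 6-(benzyloxy)-4-(methoxymethoxy)-1-benzofuran-2-carboxylate F8.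
- Lactone 9 would be opened by the lithium enolate of acetone to 8-hydroxy-8-methylnonane-2,4-dione F9.
- The polyanion of F9 (LiN(i-Pr)2, deprotonated at the terminal methyl) would be aroylated by F8 to give 10.
- The price is possible competing deprotonation of F9 at its methylene instead of its methyl group.

**Step 11.** The most likely failures are partial migration to C5, thermal loss of the prenyl group by ionisation of the allylic ether, and further rearrangement of the dienone before it is trapped.
Fallback: make the C7–C bond by cross-coupling at low temperature, setting out from 15 and returning at 18.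
- ortho-Iodination of 15 (N-iodosuccinimide, MeCN, 0 °C) would give 2-[7-(acetyloxy)-2,2-dimethylchroman-5-yl]-6-hydroxy-7-iodo-1-benzofuran-4-yl acetate F10.
- Branch-selective allyl–aryl Suzuki–Miyaura coupling with prenylboronic acid pinacol ester (Pd(OAc)2, bulky biarylphosphine, K3PO4, THF/H2O) would give 18.
- 18 would be deacetylated directly under the conditions of step 12; any acetate lost during the coupling converges on 20.

**Step 1.** The most likely failures are over-alkylation to the 2,4-dibenzyl ether and C-benzylation of the ambident phloroglucinol-type anion, which would erode the regiocontrol on which all later phenol differentiation rests.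
Fallback: use the two selectivities that are best established in this series, setting out from 1 and returning at 3 (replacing steps 1 and 2).
- Double benzylation of 1 (BnBr, K2CO3) would give 2,4-bis(benzyloxy)-6-hydroxybenzaldehyde F11.
- MOM protection of the remaining chelated phenol (NaH, MOMCl) would give 2,4-bis(benzyloxy)-6-(methoxymethoxy)benzaldehyde F12.
- Transfer hydrogenolysis (10% Pd/C, cyclohexa-1,4-diene) would give 2,4-dihydroxy-6-(methoxymethoxy)benzaldehyde F13.
- In F13 only the 4-hydroxyl is free of chelation, so benzylation (BnBr, NaHCO3) would give 3.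

## Further compounds

F1 | step 6 | 5-(benzyloxy)-2-(2,2-dibromoethenyl)-3-(methoxymethoxy)phenol | Oc1cc(OCc2ccccc2)cc(OCOC)c1C=C(Br)Br
F2 | step 6 | 6-(benzyloxy)-2-bromo-4-(methoxymethoxy)-1-benzofuran | Brc1cc2c(OCOC)cc(OCc3ccccc3)cc2o1
F3 | step 6 | 2,2-dimethylchroman-5,7-diol | CC1(C)CCc2c(O)cc(O)cc2O1
F4 | step 6 | 7-[(tert-butyldimethylsilyl)oxy]-2,2-dimethylchroman-5-ol | CC1(C)CCc2c(O)cc(O[Si](C)(C)C(C)(C)C)cc2O1
F5 | step 6 | 7-[(tert-butyldimethylsilyl)oxy]-2,2-dimethylchroman-5-yl trifluoromethanesulfonate | CC1(C)CCc2c(OS(=O)(=O)C(F)(F)F)cc(O[Si](C)(C)C(C)(C)C)cc2O1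
F6 | step 6 | tert-butyl{[2,2-dimethyl-5-(4,4,5,5-tetramethyl-1,3,2-dioxaborolan-2-yl)chroman-7-yl]oxy}dimethylsilane | CC1(C)CCc2c(B3OC(C)(C)C(C)(C)O3)cc(O[Si](C)(C)C(C)(C)C)cc2O1
F7 | step 6 | {[5-(6-(benzyloxy)-4-(methoxymethoxy)-1-benzofuran-2-yl)-2,2-dimethylchroman-7-yl]oxy}(tert-butyl)dimethylsilane | CC1(C)CCc2c(O1)cc(O[Si](C)(C)C(C)(C)C)cc2-c1cc2c(OCOC)cc(OCc3ccccc3)cc2o1
F8 | step 5 | ethyl 6-(benzyloxy)-4-(methoxymethoxy)-1-benzofuran-2-carboxylate | CCOC(=O)c1cc2c(OCOC)cc(OCc3ccccc3)cc2o1
F9 | step 5 | 8-hydroxy-8-methylnonane-2,4-dione | CC(=O)CC(=O)CCCC(C)(C)O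
F10 | step 11 | 2-[7-(acetyloxy)-2,2-dimethylchroman-5-yl]-6-hydroxy-7-iodo-1-benzofuran-4-yl acetate | CC(=O)Oc1cc(-c2cc3c(OC(C)=O)cc(O)c(I)c3o2)c2c(c1)OC(C)(C)CC2
F11 | step 1 | 2,4-bis(benzyloxy)-6-hydroxybenzaldehyde | O=Cc1c(O)cc(OCc2ccccc2)cc1OCc1ccccc1
F12 | step 1 | 2,4-bis(benzyloxy)-6-(methoxymethoxy)benzaldehyde | O=Cc1c(OCOC)cc(OCc2ccccc2)cc1OCc1ccccc1
F13 | step 1 | 2,4-dihydroxy-6-(methoxymethoxy)benzaldehyde | O=Cc1c(O)cc(O)cc1OCOC
A1 | alternative 1 | 7-(benzyloxy)-2-[2,2-dimethyl-7-(tosyloxy)chroman-5-yl]-5-(tosyloxy)chroman-4-one (racemic) | O=C1CC(c2cc(OS(=O)(=O)c3ccc(C)cc3)cc3c2CCC(C)(C)O3)Oc2cc(OCc3ccccc3)cc(OS(=O)(=O)c3ccc(C)cc3)c12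
A2 | alternative 1 | methyl trans-6-(benzyloxy)-2-[2,2-dimethyl-7-(tosyloxy)chroman-5-yl]-4-(tosyloxy)-2,3-dihydro-1-benzofuran-3-carboxylate (racemic, one enantiomer drawn) | COC(=O)[C@@H]1[C@@H](c2cc(OS(=O)(=O)c3ccc(C)cc3)cc3c2CCC(C)(C)O3)Oc2cc(OCc3ccccc3)cc(OS(=O)(=O)c3ccc(C)cc3)c12
A3 | alternative 2 | 2-{[7-(methoxymethoxy)-2,2-dimethylchroman-5-yl]methoxy}-4,6-bis(methoxymethoxy)-3-(2-methylbut-3-en-2-yl)benzaldehyde | C=CC(C)(C)c1c(OCOC)cc(OCOC)c(C=O)c1OCc1cc(OCOC)cc2c1CCC(C)(C)O2
A4 | alternative 2 | 4,6-bis(methoxymethoxy)-2-[7-(methoxymethoxy)-2,2-dimethylchroman-5-yl]-7-(2-methylbut-3-en-2-yl)-1-benzofuran | C=CC(C)(C)c1c(OCOC)cc(OCOC)c2cc(-c3cc(OCOC)cc4c3CCC(C)(C)O4)oc12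
A5 | alternative 3 | 2-diazo-1-{5-[7-(methoxymethoxy)-2,2-dimethylchroman-5-yl]furan-2-yl}ethan-1-one | [N-]=[N+]=CC(=O)c1ccc(-c2cc(OCOC)cc3c2CCC(C)(C)O3)o1
A6 | alternative 3 | (ethynyloxy)tri(propan-2-yl)silane | C#CO[Si](C(C)C)(C(C)C)C(C)C
A7 | alternative 3 | 2-[7-(methoxymethoxy)-2,2-dimethylchroman-5-yl]-6-(triisopropylsilyloxy)-1-benzofuran-4-ol | Oc1cc(O[Si](C(C)C)(C(C)C)C(C)C)cc2oc(-c3cc(OCOC)cc4c3CCC(C)(C)O4)cc12
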